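Atom labels used throughout: C1 lactone carbonyl, O2 ring oxygen, C3 hemiketal carbon, C4 the CH that carries methyl C10, C4a and C8a ring fusion, C5 to C8 ring A, C9 the OCH2 carbon; ring B is the trimethylbenzoate.

## Analysis of the target

Target 22 is a 3,4-dihydroisocoumarin: a six-membered lactone (C1, O2, C3, C4, C4a, C8a) fused to ring A, which is substituted at every position but C7 (methyl on C5, methoxy on C6, phenol on C8). Its C3 is a hemiketal carbon that also carries the C9 oxymethylene, esterified by the fully substituted ring B acid, 2,4-dihydroxy-3,5,6-trimethylbenzoic acid. There are two adjacent stereocentres, C4 (S), a benzylic CH bearing methyl C10, and C3 (R), with the C3 hydroxyl trans to C10. C3 is not an independent problem: the lactol is in ring–chain equilibrium with the open keto acid, and the trans isomer, with the hydroxyl axial (anomeric stabilisation) and C10 axial (away from the peri methyl on C5), should be the resting state. C4 is therefore the one centre that has to be made, and it is fragile: in the open form it is benzylic and α to a ketone, and loss of water across C3–C4 would give an achiral 4-methylisocoumarin. Further sensitive points are the C9 ester next to the hemiketal (acyl shift, hydrolysis), the need to keep the C6 oxygen methylated while three other phenols are freed, and the di-ortho-substituted ring B carboxyl, which resists acyl transfer. The difficulty is thus to install one enolisable methyl-bearing centre enantioselectively on a crowded arene and to carry it through an esterification with a hindered acid. The feature used here is that the flat precursor 11 has its C9 hydroxyl allylic to the C3=C4 enol-lactone double bond, so the hydroxyl can steer a one-carbon unit onto C3=C4 as a cyclopropane in which C4 cannot enolise and whose extra carbon later becomes C10.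

## Retrosynthetic reasoning

22 from 21. The three phenols (on C8 and on ring B) are unmasked last by cutting three O–benzyl bonds in one neutral hydrogenolysis. Nothing else in 22 is reducible under those conditions, and the enolisable C4 never meets acid or base after this point.

21 from 20. The C10–H bond and the C3–OH bond are removed and C10 is reconnected to C3, which turns the methyl-bearing, enolisable C4 into a cyclopropane carbon. The forward step is a protolytic opening that must break C3–C10 and not C3–C4 or C4–C10. The donor oxygen O2 on C3 and the unsubstituted C10 direct an electrophile that way under acid, whereas base would open towards the benzylic carbon and is avoided.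

20 from 13 and 19. The ester bond between O9 and the ring B carbonyl is cut here and not later, because in 13 the C4 centre is locked and the amine base needed for a hindered acylation can do no harm. It is not cut earlier because the free C9 hydroxyl is the directing group of the step before.

13 from 11 and 12. This is the central disconnection: C4–C10 and C3–C10 are cut, removing the three-membered ring and both stereocentres at once. What remains is an achiral, planar allylic alcohol, so all asymmetric induction has to come from a chiral reagent bound to the C9 oxygen, and the one carbon of 12 must be delivered to C3=C4 on one face.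

11 from 10, and 10 from 8 and 9. The lactone bond O2–C3 is opened to an ortho-alkynyl benzoate, whose forward closure is a 6-endo attack of the ester carbonyl oxygen on the activated alkyne. The C4–C4a bond is then cut to the aryl bromide 8 and the three-carbon alkyne 9, a standard sp–sp2 coupling.

8 from 1 by way of 2 to 7. In 8 the bromine is meta to both ring oxygens and flanked by the methyl and the carboxyl carbon, which is the pattern that 1 gives by two successive electrophilic formylations ortho to bromine. The first formyl group is reduced to the C5 methyl and the second is oxidised to the C1 carboxyl. While the second is still an aldehyde it serves as the chelating handle to exchange the neighbouring methyl ether for a benzyl ether, which differentiates the C8 and C6 oxygens.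

19 from 14 by way of 15 to 18. Ring B lacks only one methyl relative to commercial 14, and its single free ring position accepts a formyl group that is hydrogenolysed to that methyl. Benzylation, cleavage of the hindered methyl ester and chlorination give the acylating agent.

## Alternatives that were turned down

Alternative 1: Ring A is disconnected across C4a–C5 and C8–C8a. In the forward sense the oxygenated diene A2 would add to the alkynoate A3, whose alkyne carbons become C8a and C4a, and the adduct would aromatise by expelling one alkoxy group to give the phenol A1 with the whole side chain and ring B in place.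
- For: ring A arrives with every substituent in a defined position, the C8 phenol is born free and already distinguished from the C6 methyl ether, and the plan is convergent. On regiochemical certainty of ring A and on convergence A1 is stronger than the route chosen, which relies on two electrophilic substitutions.
- Against: the C4 stereocentre of A3 is propargylic to an ynoate, where base or heat can shift the triple bond into an allene and erase the configuration. The new C4a–C5 bond joins a branched alkyne carbon to a methyl-bearing diene terminus, a crowded cycloaddition that would need heat. A3 needs two stereocentres from separate asymmetric chemistry, one of which (the silyloxy carbon, later C3) is oxidised away. Three operations remain after the cycloaddition: desilylation beside an ester with the risk of a 1,2-acyl shift, oxidation to the ketone while C4 is enolisable, and hydrogenolysis.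
- What the chosen route offers instead: a C4 centre created late from a flat achiral precursor by reagent control, kept non-enolisable until two steps from the end, with no throw-away stereocentre.

Alternative 2: The lactol is traced back to the five-membered ketol A5, a 2-hydroxyindan-1-one in which C1 and C3 of the target are still bonded. In the forward sense a periodate-type oxidant would cleave that ketone–carbinol bond: the ketone carbon becomes the C1 carboxylic acid, the carbinol carbon becomes the C3 ketone, and the acid adds to the ketone to close the lactol A4, which is identical with 21.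
- For: ketol cleavage is dependable, delivers both carbons at the right oxidation level in one non-basic step, and the indanone stereocentre that becomes C4 is β to the ketone and cannot enolise before the cleavage. On the certainty of its key event this plan is stronger than the cyclopropanation proposed here, and since it meets the chosen route at 21 the endgame is equal.
- Against: A5 is costly. An indanone must be annulated onto the crowded arene, the benzylic methyl centre needs its own asymmetric step, and a fully substituted carbinol carrying the acyloxymethyl group must be built on the α-carbon. Tertiary α-ketols can also undergo acyloin-type rearrangement under acid or base. A carbocycle is assembled only to be cut.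
- What the chosen route offers instead: a shorter, flatter approach in which precursor 11 needs no stereochemistry at all and the single asymmetric step also supplies C10.

Alternative 3: Ring B is disconnected at the bond from its carboxyl-bearing carbon to the hydroxylated neighbour and at the bond between its two adjacent methyl-bearing carbons. In the forward sense the C9 alcohol is first esterified with a small but-2-ynoyl group to give A8, the bis(silyloxy) diene A7 adds to the ynoate, and loss of an alkoxy group with desilylation gives the resorcinol ester A6.
- For: it avoids the one awkward esterification of the chosen route, the union of a neopentyl-like alcohol with a di-ortho-substituted aroyl chloride, and ring B appears with free phenols, saving two benzyl ethers. On both points A6 is stronger.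
- Against: the main step is spent on the easiest part of the molecule, since ring B is two steps from commercial 14. The real problem, C4 and the hemiketal, is left to separate asymmetric synthesis of the side chain of A8, followed by deprotection and oxidation next to the ester. The cycloaddition must create a hexasubstituted benzene by joining two methyl-bearing carbons, using a tetrasubstituted, hydrolytically fragile diene and an unactivated butynoate, so open-chain Michael-type adducts and diene decomposition are likely competitors.
- What the chosen route offers instead: it accepts the hindered acylation (an alkylative esterification is held in reserve) and places its key step where the structural difficulty lies.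

Key step: step 10

Assumption: the face selectivity of the dioxaborolane reagent is taken to follow the sense established for (E)-3-aryl allylic alcohols, which calls for the (4S,5S) reagent here.

## Route

Step 1
Reactants: 1 1-bromo-3,5-dimethoxybenzene
Product: 2 2-bromo-4,6-dimethoxybenzaldehyde
Conditions: POCl3, DMF, 0 → 90 °C; then ice/H2O
Reagents that add atoms: N,N-dimethylformamide CN(C)C=O (formyl carbon); water O (formyl oxygen)
Why: Vilsmeier–Haack formylation; the chloroiminium ion should attack the position ortho to bromine, which is para to one methoxy and ortho to the other, in preference to the more crowded site between the two methoxy groups, and hydrolysis of the iminium gives the aldehyde.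

Step 2
Reactants: 2 2-bromo-4,6-dimethoxybenzaldehyde
Product: 3 1-bromo-3,5-dimethoxy-2-methylbenzene
Conditions: Et3SiH, TFA, CH2Cl2, 0 °C → rt
Reagents that add atoms: none
Why: Ionic hydrogenation of an aryl aldehyde whose benzylic cation is stabilised by ortho and para methoxy groups; the aryl bromide, which catalytic hydrogenation would remove, is left alone.

Step 3
Reactants: 3 1-bromo-3,5-dimethoxy-2-methylbenzene
Product: 4 2-bromo-4,6-dimethoxy-3-methylbenzaldehyde
Conditions: POCl3, DMF, 0 → 90 °C; then ice/H2O
Reagents that add atoms: N,N-dimethylformamide CN(C)C=O (formyl carbon); water O (formyl oxygen)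
Why: Second Vilsmeier–Haack formylation; the open positions are the one ortho to bromine (para to a methoxy) and the one between the methoxy groups, and the preference of step 1 should again send the iminium ion next to bromine, leaving bromine flanked by CH3 and CHO.

Step 4
Reactants: 4 2-bromo-4,6-dimethoxy-3-methylbenzaldehyde
Product: 5 2-bromo-6-hydroxy-4-methoxy-3-methylbenzaldehyde
Conditions: BCl3, CH2Cl2, −78 → 0 °C; then H2O
Reagents that add atoms: none
Why: Chelation-controlled ether cleavage; BCl3 bridges the aldehyde oxygen and the ortho methoxy oxygen and chloride removes only that methyl, while the methoxy para to the aldehyde cannot chelate and stays.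

Step 5
Reactants: 5 2-bromo-6-hydroxy-4-methoxy-3-methylbenzaldehyde
Product: 6 6-(benzyloxy)-2-bromo-4-methoxy-3-methylbenzaldehyde
Conditions: BnBr, K2CO3, DMF, rt
Reagents that add atoms: benzyl bromide BrCc1ccccc1
Why: Williamson ether synthesis on the phenoxide; the benzyl group masks the future C8 phenol through the carbenoid and acylation steps and leaves in the final hydrogenolysis.

Step 6
Reactants: 6 6-(benzyloxy)-2-bromo-4-methoxy-3-methylbenzaldehyde
Product: 7 6-(benzyloxy)-2-bromo-4-methoxy-3-methylbenzoic acid
Conditions: NaClO2, NaH2PO4, 2-methyl-2-butene, t-BuOH/H2O, rt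
Reagents that add atoms: sodium chlorite [Na+].[O-]Cl=O
Why: Pinnick oxidation of the aldehyde to the acid; excess 2-methyl-2-butene traps HOCl so that the electron-rich ring is not chlorinated.

Step 7
Reactants: 7 6-(benzyloxy)-2-bromo-4-methoxy-3-methylbenzoic acid
Product: 8 methyl 6-(benzyloxy)-2-bromo-4-methoxy-3-methylbenzoate
Conditions: MeI, K2CO3, DMF, rt
Reagents that add atoms: iodomethane CI
Why: O-alkylation of the carboxylate (SN2 at MeI), which is indifferent to the two ortho substituents that would block acid-catalysed esterification.

Step 8
Reactants: 8 methyl 6-(benzyloxy)-2-bromo-4-methoxy-3-methylbenzoate; 9 propargyl alcohol (prop-2-yn-1-ol)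
Product: 10 methyl 6-(benzyloxy)-2-(3-hydroxyprop-1-yn-1-yl)-4-methoxy-3-methylbenzoate
Conditions: PdCl2(PPh3)2 (5 mol%), CuI (10 mol%), Et3N/DMF, degassed, 80 °C
Reagents that add atoms: none
Why: Sonogashira coupling; the ortho ester activates the C–Br bond for oxidative addition to zerovalent palladium and heating compensates for the two flanking groups, forming the C4–C4a bond.

Step 9
Reactants: 10 methyl 6-(benzyloxy)-2-(3-hydroxyprop-1-yn-1-yl)-4-methoxy-3-methylbenzoate
Product: 11 8-(benzyloxy)-3-(hydroxymethyl)-6-methoxy-5-methyl-1H-isochromen-1-one (the 3-(hydroxymethyl)isocoumarin)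
Conditions: AgOTf (10 mol%), TsOH·H2O (20 mol%), H2O (2 equiv), ClCH2CH2Cl, 60 °C
Reagents that add atoms: water O (lactone carbonyl oxygen)
Why: AgOTf-catalysed 6-endo-dig cyclisation; the ester carbonyl oxygen attacks the activated alkyne at the carbon remote from the arene, the resulting 1-methoxyisochromenylium ion is hydrolysed at C1 with loss of the methyl group as its alcohol, and protonolysis of the C4–Ag bond gives C4–H.

Step 10
Reactants: 11 8-(benzyloxy)-3-(hydroxymethyl)-6-methoxy-5-methyl-1H-isochromen-1-one; 12 diiodomethane
Product: 13 (1aS,7bS)-4-(benzyloxy)-1a-(hydroxymethyl)-6-methoxy-7-methyl-1a,7b-dihydrocyclopropa[c]isochromen-3(1H)-one (in the atom labels used here: C10 bridges C3 and C4 on one face, both S, ring cis-fused)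
Conditions: Et2Zn, 12, DME, CH2Cl2, −10 °C [gives Zn(CH2I)2·DME]; then 11 and (4S,5S)-2-butyl-N,N,N′,N′-tetramethyl-1,3,2-dioxaborolane-4,5-dicarboxamide (1.2 equiv), −10 °C → rt; aq. NH4Cl, then diethanolamine wash
Reagents that add atoms: none
Why: Proposed new method: the closest known reaction is the enantioselective Simmons–Smith cyclopropanation of allylic alcohols by Zn(CH2I)2 in the presence of a tartramide-derived butyl dioxaborolane, which has not been shown on the C3=C4 bond of an isocoumarin, an enol-lactone alkene. The C9 hydroxyl of 11 is converted by the carbenoid into a zinc alkoxide that binds to boron, an amide carbonyl of the ligand holds a second Zn(CH2I)2, and CH2 is passed to the alkene through the concerted butterfly transition state. C4–C10 and C3–C10 form together on one face, so the three-membered ring closes by a concerted [2+1] syn addition and can only be cis-fused to the lactone ring. C3 and C4 are both set in this one event and both by the ligand, because the planar bicycle has no facial bias of its own; carrying over the sense found with (E)-3-aryl allylic alcohols, which share the trans relation of CH2OH and aryl, the (4S,5S) reagent should deliver CH2 to the face that gives the (3S,4S) cyclopropane. Reactivity is expected because O2 feeds electron density into C3=C4 as in an enol ester, a class that the carbenoid Zn(CH2I)2 does cyclopropanate, and because transfer is intramolecular within the alkoxide complex. The step needs enantiofacial selectivity and chemoselectivity for the alkene over the lactone carbonyl and the electron-rich arene, and the allylic hydroxyl secures both by anchoring the carbenoid next to C3=C4. A neutral work-up (NH4Cl, removal of BuB(OH)2 as its diethanolamine adduct) replaces the usual alkaline peroxide so that the cyclopropyl lactone is not hydrolysed.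

Step 11
Reactants: 14 atraric acid (methyl 2,4-dihydroxy-3,6-dimethylbenzoate)
Product: 15 methyl 3-formyl-4,6-dihydroxy-2,5-dimethylbenzoate (formyl group on the one free ring position of 14)
Conditions: Cl2CHOMe, TiCl4, CH2Cl2, 0 °C → rt; then H2O
Reagents that add atoms: dichloromethyl methyl ether COC(Cl)Cl (formyl carbon); water O (formyl oxygen)
Why: Rieche formylation; the only unsubstituted ring carbon is ortho to one hydroxyl and para to the other, so the TiCl4-bound phenoxide is attacked there and the α-chloro ether is hydrolysed to the aldehyde on work-up.

Step 12
Reactants: 15 methyl 3-formyl-4,6-dihydroxy-2,5-dimethylbenzoate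
Product: 16 methyl 2,4-dihydroxy-3,5,6-trimethylbenzoate
Conditions: H2 (1 atm), Pd/C, AcOH, cat. HCl, rt
Reagents that add atoms: none
Why: Catalytic hydrogenolysis of an ortho-hydroxybenzaldehyde to the methylphenol by way of the benzylic alcohol, the classical way of placing C-methyl groups on resorcinol esters; the ester and the arene are not reduced.

Step 13
Reactants: 16 methyl 2,4-dihydroxy-3,5,6-trimethylbenzoate
Product: 17 methyl 2,4-bis(benzyloxy)-3,5,6-trimethylbenzoate
Conditions: BnBr, K2CO3, DMF, 60 °C
Reagents that add atoms: benzyl bromide BrCc1ccccc1
Why: Double Williamson etherification; warming is needed for the hydrogen-bonded hydroxyl ortho to the ester, and C-alkylation is excluded because no ring position is free.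

Step 14
Reactants: 17 methyl 2,4-bis(benzyloxy)-3,5,6-trimethylbenzoate
Product: 18 2,4-bis(benzyloxy)-3,5,6-trimethylbenzoic acid
Conditions: KOtBu, H2O (0.25 equiv per KOtBu), THF, rt → 50 °C; then aq. HCl
Reagents that add atoms: water O (as hydroxide; carboxyl oxygen)
Why: Saponification of a di-ortho-substituted methyl benzoate by poorly solvated hydroxide generated from KOtBu and a little water, which attacks the acyl carbon where aqueous alkali fails; benzyl ethers are stable to base.

Step 15
Reactants: 18 2,4-bis(benzyloxy)-3,5,6-trimethylbenzoic acid
Product: 19 2,4-bis(benzyloxy)-3,5,6-trimethylbenzoyl chloride (used crude)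
Conditions: (COCl)2, cat. DMF, CH2Cl2, 0 °C → rt
Reagents that add atoms: oxalyl chloride ClC(=O)C(=O)Cl
Why: Acid chloride formation through the catalytic chloroiminium ion from DMF; the gaseous by-products leave and the crude chloride goes directly into the acylation.

Step 16
Reactants: 13 the cyclopropane alcohol; 19 2,4-bis(benzyloxy)-3,5,6-trimethylbenzoyl chloride
Product: 20 [(1aS,7bS)-4-(benzyloxy)-6-methoxy-7-methyl-3-oxo-1a,7b-dihydrocyclopropa[c]isochromen-1a(1H)-yl]methyl 2,4-bis(benzyloxy)-3,5,6-trimethylbenzoate
Conditions: Et3N, DMAP (1 equiv), CH2Cl2, 0 °C → rt
Reagents that add atoms: none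
Why: DMAP-mediated acyl transfer through the N-acylpyridinium ion, which is needed for a di-ortho-substituted aroyl chloride; the amine base is harmless at this stage because C4 is a cyclopropane carbon and has no enolisable position, and neither stereocentre is touched.

Step 17
Reactants: 20 the acylated cyclopropane
Product: 21 [(3R,4S)-8-(benzyloxy)-3-hydroxy-6-methoxy-4,5-dimethyl-1-oxo-3,4-dihydro-1H-isochromen-3-yl]methyl 2,4-bis(benzyloxy)-3,5,6-trimethylbenzoate
Conditions: TsOH·H2O (1.5 equiv), 1,4-dioxane/H2O (5:1), 50 °C
Reagents that add atoms: water O (C3 hydroxyl)
Why: Acid-promoted protolytic ring opening of an acyloxycyclopropane (a cyclopropanol ester), the known route from such rings to α-methyl carbonyl compounds: the proton adds to unsubstituted C10 and the C3–C10 bond breaks towards the cation at C3, which is stabilised by O2 and can be bridged by the C9 ester carbonyl, before water adds to C3. C4 keeps its configuration because none of its bonds to H, C4a, C3 or C10 is broken, and the hemiketal should settle by ring–chain equilibration with the hydroxyl trans to the new methyl (hydroxyl axial, methyl axial away from the C5 methyl).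

Step 18
Reactants: 21 the tri-O-benzyl hemiketal
Product: 22 [(3R,4S)-3,8-dihydroxy-6-methoxy-4,5-dimethyl-1-oxo-3,4-dihydro-1H-isochromen-3-yl]methyl 2,4-dihydroxy-3,5,6-trimethylbenzoate (target)
Conditions: H2 (1 atm), Pd/C, EtOAc, rt
Reagents that add atoms: none
Why: Hydrogenolysis of three aryl benzyl ethers under neutral conditions; an aprotic solvent avoids ketal exchange at C3, and the lactol, the esters and the C4 centre are not affected.

## Compound list

1 | 1-bromo-3,5-dimethoxybenzene | COc1cc(Br)cc(OC)c1 | starting material
2 | 2-bromo-4,6-dimethoxybenzaldehyde | COc1cc(Br)c(C=O)c(OC)c1 | intermediate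
3 | 1-bromo-3,5-dimethoxy-2-methylbenzene | COc1cc(Br)c(C)c(OC)c1 | intermediate
4 | 2-bromo-4,6-dimethoxy-3-methylbenzaldehyde | COc1cc(OC)c(C=O)c(Br)c1C | intermediate
5 | 2-bromo-6-hydroxy-4-methoxy-3-methylbenzaldehyde | COc1cc(O)c(C=O)c(Br)c1C | intermediate
6 | 6-(benzyloxy)-2-bromo-4-methoxy-3-methylbenzaldehyde | COc1cc(OCc2ccccc2)c(C=O)c(Br)c1C | intermediate
7 | 6-(benzyloxy)-2-bromo-4-methoxy-3-methylbenzoic acid | COc1cc(OCc2ccccc2)c(C(=O)O)c(Br)c1C | intermediate
8 | methyl 6-(benzyloxy)-2-bromo-4-methoxy-3-methylbenzoate | COC(=O)c1c(Br)c(C)c(OC)cc1OCc1ccccc1 | intermediate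
9 | propargyl alcohol (prop-2-yn-1-ol) | C#CCO | starting material
10 | methyl 6-(benzyloxy)-2-(3-hydroxyprop-1-yn-1-yl)-4-methoxy-3-methylbenzoate | COC(=O)c1c(C#CCO)c(C)c(OC)cc1OCc1ccccc1 | intermediate
11 | 8-(benzyloxy)-3-(hydroxymethyl)-6-methoxy-5-methyl-1H-isochromen-1-one | COc1cc(OCc3ccccc3)c2c(c1C)C=C(CO)OC2=O | intermediate
12 | diiodomethane | ICI | starting material
13 | (1aS,7bS)-4-(benzyloxy)-1a-(hydroxymethyl)-6-methoxy-7-methyl-1a,7b-dihydrocyclopropa[c]isochromen-3(1H)-one | COc1cc(OCc3ccccc3)c2c(c1C)[C@@H]4C[C@]4(CO)OC2=O | intermediate
14 | atraric acid (methyl 2,4-dihydroxy-3,6-dimethylbenzoate) | COC(=O)c1c(C)cc(O)c(C)c1O | starting material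
15 | methyl 3-formyl-4,6-dihydroxy-2,5-dimethylbenzoate | COC(=O)c1c(C)c(C=O)c(O)c(C)c1O | intermediate
16 | methyl 2,4-dihydroxy-3,5,6-trimethylbenzoate | COC(=O)c1c(C)c(C)c(O)c(C)c1O | intermediate
17 | methyl 2,4-bis(benzyloxy)-3,5,6-trimethylbenzoate | COC(=O)c1c(C)c(C)c(OCc2ccccc2)c(C)c1OCc1ccccc1 | intermediate
18 | 2,4-bis(benzyloxy)-3,5,6-trimethylbenzoic acid | OC(=O)c1c(C)c(C)c(OCc2ccccc2)c(C)c1OCc1ccccc1 | intermediate
19 | 2,4-bis(benzyloxy)-3,5,6-trimethylbenzoyl chloride | ClC(=O)c1c(C)c(C)c(OCc2ccccc2)c(C)c1OCc1ccccc1 | intermediate
20 | [(1aS,7bS)-4-(benzyloxy)-6-methoxy-7-methyl-3-oxo-1a,7b-dihydrocyclopropa[c]isochromen-1a(1H)-yl]methyl 2,4-bis(benzyloxy)-3,5,6-trimethylbenzoate | COc1cc(OCc3ccccc3)c2c(c1C)[C@@H]4C[C@]4(COC(=O)c5c(C)c(C)c(OCc6ccccc6)c(C)c5OCc5ccccc5)OC2=O | intermediate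
21 | [(3R,4S)-8-(benzyloxy)-3-hydroxy-6-methoxy-4,5-dimethyl-1-oxo-3,4-dihydro-1H-isochromen-3-yl]methyl 2,4-bis(benzyloxy)-3,5,6-trimethylbenzoate | COc1cc(OCc3ccccc3)c2c(c1C)[C@H](C)[C@](O)(COC(=O)c1c(C)c(C)c(OCc3ccccc3)c(C)c1OCc3ccccc3)OC2=O | intermediate
22 | [(3R,4S)-3,8-dihydroxy-6-methoxy-4,5-dimethyl-1-oxo-3,4-dihydro-1H-isochromen-3-yl]methyl 2,4-dihydroxy-3,5,6-trimethylbenzoate | COc1cc(O)c2c(c1C)[C@H](C)[C@](O)(COC(=O)c1c(C)c(C)c(O)c(C)c1O)OC2=O | target

## Step count and least certain steps

Total: 18 steps. Longest linear sequence: 13 steps (steps 1 to 10, then 16 to 18); the ring B branch (steps 11 to 15) has 5 steps.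

Step 10 (key step, proposed new method). The most likely failures are low conversion and poor facial selectivity. The enol-lactone alkene is conjugated through the arene with the lactone carbonyl and is a weaker nucleophile than the allylic alcohols on which the reagent is established. The zinc alkoxide may also chelate to O2 instead of binding boron, which would loosen ligand control. A further risk is opening of the product cyclopropane by the ZnI2 that accumulates.

The fallback uses only known chemistry, sets out from 10 and returns at 21. Iodocyclisation of 10 (I2, NaHCO3, MeCN, rt; 6-endo closure of ortho-alkynyl benzoates onto an iodonium ion) should give 8-(benzyloxy)-3-(hydroxymethyl)-4-iodo-6-methoxy-5-methylisocoumarin F1. Negishi coupling (MeZnCl, Pd(PPh3)4, THF, 50 °C) should replace iodine by the C10 methyl to give 8-(benzyloxy)-3-(hydroxymethyl)-6-methoxy-4,5-dimethylisocoumarin F2. Acylation with 19 (Et3N, DMAP, CH2Cl2) should give the ring B ester of the 4-methylisocoumarin F3. The enol lactone of F3 is then opened with LiOH in aqueous THF at 0 °C, and acidification with aq. HCl lets the keto acid close to the lactol. This gives the racemate, that is 21 together with its enantiomer, the (3S,4R) tri-O-benzyl hemiketal F4, which would be separated on a chiral stationary phase; 21 continues with step 18. The cost is the loss of half the material at a late stage.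

Step 17. The most likely failure is sluggish protonation at C10, because O2 is acylated and is a weaker donor than a free or silylated cyclopropanol oxygen. Forcing the acid would then erode the C4 configuration through enolisation of the open keto acid or dehydration to the 4-methylisocoumarin, or would divert cleavage to the C4–C10 bond.

The fallback sets out from 20 and returns at 21, replacing the proton by a soft metal electrophile. Hg(OCOCF3)2 in THF/H2O at rt, followed by aq. NaCl, should attack C10, break C3–C10 and give the C10-chloromercurio hemiketal, [(3R,4S)-8-(benzyloxy)-4-[(chloromercurio)methyl]-3-hydroxy-6-methoxy-5-methyl-1-oxo-3,4-dihydro-1H-isochromen-3-yl]methyl 2,4-bis(benzyloxy)-3,5,6-trimethylbenzoate F5. Radical demercuration (Bu3SnH, cat. AIBN, THF, rt) would then turn CH2HgCl into the methyl group of 21 without any Brønsted acid.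

Step 16. The most likely failure is slow acyl transfer between a di-ortho-substituted aroyl chloride and a neopentyl-like alcohol. Long exposure to amine base could let the lactone acyl group migrate to O9, freeing a cyclopropanol that opens.

The fallback sets out from 13 and 18 and returns at 20. A Mitsunobu esterification (PPh3, DIAD, THF, 0 °C → rt) activates the alcohol instead of the acid, so the hindered carboxylate acts as an oxygen nucleophile at C9 and the crowded acyl carbon is never attacked. No new compound is formed on the way.

Step 8. The most likely failure is slow oxidative addition at a C–Br bond flanked by an ester and a methyl group, with oxidative dimerisation of 9 consuming the alkyne in the meantime.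

The fallback sets out from 8 and returns at 10. An aromatic Finkelstein exchange (NaI, CuI, trans-N,N′-dimethylcyclohexane-1,2-diamine, dioxane, 110 °C) should give methyl 6-(benzyloxy)-2-iodo-4-methoxy-3-methylbenzoate F6, which should couple with 9 at rt under the conditions of step 8.

## Further compounds

F1 | step 10 | 8-(benzyloxy)-3-(hydroxymethyl)-4-iodo-6-methoxy-5-methyl-1H-isochromen-1-one | COc1cc(OCc3ccccc3)c2c(c1C)C(I)=C(CO)OC2=O
F2 | step 10 | 8-(benzyloxy)-3-(hydroxymethyl)-6-methoxy-4,5-dimethyl-1H-isochromen-1-one | COc1cc(OCc3ccccc3)c2c(c1C)C(C)=C(CO)OC2=O
F3 | step 10 | [8-(benzyloxy)-6-methoxy-4,5-dimethyl-1-oxo-1H-isochromen-3-yl]methyl 2,4-bis(benzyloxy)-3,5,6-trimethylbenzoate | COc1cc(OCc3ccccc3)c2c(c1C)C(C)=C(COC(=O)c1c(C)c(C)c(OCc3ccccc3)c(C)c1OCc1ccccc1)OC2=O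
F4 | step 10 | [(3S,4R)-8-(benzyloxy)-3-hydroxy-6-methoxy-4,5-dimethyl-1-oxo-3,4-dihydro-1H-isochromen-3-yl]methyl 2,4-bis(benzyloxy)-3,5,6-trimethylbenzoate (enantiomer of 21) | COc1cc(OCc3ccccc3)c2c(c1C)[C@@H](C)[C@@](O)(COC(=O)c1c(C)c(C)c(OCc3ccccc3)c(C)c1OCc3ccccc3)OC2=O
F5 | step 17 | [(3R,4S)-8-(benzyloxy)-4-[(chloromercurio)methyl]-3-hydroxy-6-methoxy-5-methyl-1-oxo-3,4-dihydro-1H-isochromen-3-yl]methyl 2,4-bis(benzyloxy)-3,5,6-trimethylbenzoate | COc1cc(OCc3ccccc3)c2c(c1C)[C@H](C[Hg]Cl)[C@](O)(COC(=O)c1c(C)c(C)c(OCc3ccccc3)c(C)c1OCc3ccccc3)OC2=O
F0 | step 16 | none | none
F6 | step 8 | methyl 6-(benzyloxy)-2-iodo-4-methoxy-3-methylbenzoate | COC(=O)c1c(I)c(C)c(OC)cc1OCc1ccccc1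
A1 | alternative 1 | benzyl 2-[(2S,3R)-4-{[2,4-bis(benzyloxy)-3,5,6-trimethylbenzoyl]oxy}-3-[(tert-butyldimethylsilyl)oxy]butan-2-yl]-6-hydroxy-4-methoxy-3-methylbenzoate | COc1cc(O)c(C(=O)OCc2ccccc2)c(c1C)[C@H](C)[C@@H](O[Si](C)(C)C(C)(C)C)COC(=O)c1c(C)c(C)c(OCc2ccccc2)c(C)c1OCc1ccccc1
A2 | alternative 1 | [(1,3-dimethoxypenta-1,3-dien-1-yl)oxy]trimethylsilane | CC=C(OC)C=C(OC)O[Si](C)(C)C
A3 | alternative 1 | benzyl (4S,5R)-6-{[2,4-bis(benzyloxy)-3,5,6-trimethylbenzoyl]oxy}-5-[(tert-butyldimethylsilyl)oxy]-4-methylhex-2-ynoate | O=C(OCc1ccccc1)C#C[C@H](C)[C@@H](O[Si](C)(C)C(C)(C)C)COC(=O)c1c(C)c(C)c(OCc2ccccc2)c(C)c1OCc1ccccc1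
A4 | alternative 2 | [(3R,4S)-8-(benzyloxy)-3-hydroxy-6-methoxy-4,5-dimethyl-1-oxo-3,4-dihydro-1H-isochromen-3-yl]methyl 2,4-bis(benzyloxy)-3,5,6-trimethylbenzoate (identical with 21) | COc1cc(OCc3ccccc3)c2c(c1C)[C@H](C)[C@](O)(COC(=O)c1c(C)c(C)c(OCc3ccccc3)c(C)c1OCc3ccccc3)OC2=O
A5 | alternative 2 | [(3S)-7-(benzyloxy)-2-hydroxy-5-methoxy-3,4-dimethyl-1-oxo-2,3-dihydro-1H-inden-2-yl]methyl 2,4-bis(benzyloxy)-3,5,6-trimethylbenzoate (either configuration at the carbinol carbon) | COc1cc(OCc3ccccc3)c2c(c1C)[C@H](C)C(O)(COC(=O)c1c(C)c(C)c(OCc3ccccc3)c(C)c1OCc3ccccc3)C2=O
A6 | alternative 3 | benzyl 6-(benzyloxy)-2-[(2S,3R)-3-[(tert-butyldimethylsilyl)oxy]-4-[(2,4-dihydroxy-3,5,6-trimethylbenzoyl)oxy]butan-2-yl]-4-methoxy-3-methylbenzoate | Cc1c(C)c(O)c(C)c(O)c1C(=O)OC[C@H](O[Si](C)(C)C(C)(C)C)[C@@H](C)c1c(C)c(OC)cc(OCc2ccccc2)c1C(=O)OCc1ccccc1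
A7 | alternative 3 | [(1-methoxy-2-methylpenta-1,3-diene-1,3-diyl)bis(oxy)]bis(trimethylsilane) | CC=C(O[Si](C)(C)C)C(C)=C(OC)O[Si](C)(C)C
A8 | alternative 3 | benzyl 6-(benzyloxy)-2-[(2S,3R)-4-(but-2-ynoyloxy)-3-[(tert-butyldimethylsilyl)oxy]butan-2-yl]-4-methoxy-3-methylbenzoate | CC#CC(=O)OC[C@H](O[Si](C)(C)C(C)(C)C)[C@@H](C)c1c(C)c(OC)cc(OCc2ccccc2)c1C(=O)OCc1ccccc1
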